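## The problem

Compound 21 is a bicyclic C20 diterpenoid of the labdane type (locants as in the remark before the steps). Rings A and B are cis-fused: H5 and the angular C10 methyl lie on the same (β) face. Ring B holds a tetrasubstituted C8=C9 alkene that carries a hydroxymethyl group (C17) on C8 and, on C9, a two-carbon chain (C11–C12) ending in a β-substituted butenolide (C13–C16); ring A carries the C4 gem-dimethyl group. Four stereocentres must be set, (2S,5R,6S,10S): the carbinols C2 and C6, the ring-fusion methine C5 and the quaternary C10. C2 is 1,3 to C10 across ring A, so a short tether from the C2 oxygen can deliver a carbon to C10 on one face only; a cis-selective bond formation across C5=C10 then fixes C5, and C6 can be set afterwards by reduction of a ketone in the rigid cis-fused frame. The butenolide does not tolerate strong base, hydride or nucleophiles and should come last; the C17 hydroxyl lies cis to the C11 branch across C8=C9 and will close onto any carbonyl at C11 unless it is masked. The enabling feature is that C6 and C8 are 1,5-related across the cis C5–C10 bond and C8 bears an oxygenated carbon: ring B is a latent 1,5-diketone, so C6, C7, C8, C9, C17 and O17 map onto a 5-methyl-3(2H)-furanone (ring oxygen = O17) that can be joined to the ring A alkene C5=C10 by (2+2) photocycloaddition and retro-aldol opening, with C11 as a carboxylate that ties the furanone to O2.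

## Retrosynthesis

**C12–C13.** The butenolide is attached last. With O17 masked as the silyl ether 20, cutting the sp3–sp2 bond C12–C13 gives the commercial bromobutenolide 18 and the terminal diene 17, whose alkylborane 19 is the nucleophile. A cut at C11–C12 would need an allylic electrophile beside the tetrasubstituted alkene and a heteroaryl-methyl nucleophile whose ring must later be oxidised in the presence of that alkene; the C12–C13 cut brings the butenolide in intact. The forward reaction must hydroborate the vinyl group only.

**C11=C12.** A Wittig transform removes C12 and turns C11 into an aldehyde, which exists as the lactol 16 with the cis C2 hydroxyl; one oxidation level higher it is the unsaturated δ-lactone 15. This costs one carbon and gains the six-membered C2–O–C11 bridge on which the earlier steps depend. O17 must stay silylated, since a free C17 hydroxyl cis to a C11 carbonyl would close a five-membered lactol and aromatise. The forward steps are a partial hydride reduction and a methylenation.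

**Ring B adjustment.** The conjugated alkene and the C6 carbinol of 15 are traced to the enone 13 (C6 ketone, C7=C8, C9–H) through the allylic alcohol 14. Placing C8=C9 at the ketone stage was set aside: enone and unsaturated lactone would then compete, and the acetoacetate–enone cyclisation analogy favours the enone. After reduction only one conjugated position remains. The forward steps need face selection at C6 and a thermodynamic alkene shift.

**C7–C8.** Enone 13 is the aldol condensation product (through ketol 12) of the 1,5-diketone 11, the silyl ether of 10. The cut opens ring B and leaves a methyl ketone on C5 and an oxygenated acetyl group on C9. This is the ring closure of a Robinson-type annulation, with the β-keto-lactone carbonyl as the acceptor. The forward reaction needs the methyl ketone to act as the nucleophile and the strained lactone to survive.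

**C9–C10 and C5–C6 (key).** The carbonyl carbons C6 and C8 of 10 flank the cis C5–C10 bond, the de Mayo retron. Reconnecting C6–C9 gives cyclobutane 9; cutting C9–C10 and C5–C6 of 9 gives the furanone ester 8. An untethered union is expected to pair the more substituted alkene carbon with the β-carbon of the chromophore and to show no face preference. The ester link from O2 to C11 allows only the six-membered closure C9–C10 on the face of O2. Two rings and two stereocentres are removed. The forward reaction needs the s-cis ester rotamer and must close a bond beside the quaternary C4.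

**Assembly of 8.** The furanone is cut at C8–C9 and O17–C17 into the acetoacetate 5 and chloroacetyl chloride 6 (through the tricarbonyl 7). The ester C–O bond of 5 is cut to alcohol 2 and dioxinone 3 (through acetylketene 4). Alcohol 2 comes from β-isophorone 1 by enantioselective reduction, the only stereocentre set by reagent control.

## Roads not taken

**Alternative 1:** The cut is C5–C10, leaving the ten-membered dienedione A1 (C6 ketone, (Z)-enone C2(=O)–C1=C10, C8=C9 with both side arms). A chiral primary amine–thiourea catalyst would form the C5 enamine of the C6 ketone, which adds across the ring to C10 and gives the cis-decalin-2,6-dione A2. Its merits are real: both rings and both ring-fusion centres form in one catalytic step, the absolute configuration comes from the catalyst, and the tetrasubstituted alkene with C11 and C17 is already in place. In bond economy it is better than the chosen plan. Its weak points are the assembly of A1 (a medium ring with a Z-trisubstituted enone and a tetrasubstituted alkene) and the enamine regiochemistry: C5 is a methylene beside the quaternary C4, whereas C7 is less hindered and allylic. The C5 nucleophile must also create the quaternary C10, and the C2 and C6 ketones must then be reduced selectively, C2 with no neighbouring control element. Against this the chosen plan sets a C2 centre obtained by reduction of a cheap ketone, a six-membered tether that leaves no regiochemical choice, and a precursor (8) reached in three steps.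

**Alternative 2:** The cuts are C1–C10 and C4–C5. Quinone A3 and silyloxydiene A4 would combine under a chiral oxazaborolidinium Lewis acid to the cis-fused adduct A5. The enantioselective quinone Diels–Alder reaction is a dependable way to a cis ring fusion with an angular methyl group, is thermal and catalytic, and is better precedented than an ester-tethered photocycloaddition. For this target the diene must deliver C4 as a fully substituted terminus; its inward methyl group disfavours the s-cis conformer and a quaternary centre forms next to the new C4–C5 bond. After the cycloaddition ring B carries oxygen where the target carries carbon: the C9 ketone and the C8 enol ether must be exchanged for the C11–C12 chain and C17, and the tetrasubstituted alkene must be built between two former carbonyl carbons. C2 must still be reduced selectively. The chosen plan has a less certain key step but leaves every carbon of ring B, C11 and C17 in place after it.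

**Alternative 3:** The cut is C9–C10. Heating the (6Z)-triene A6 would close ring B by disrotatory 6π electrocyclisation, and a suprafacial hydrogen shift from C9 to C5 would give the cis-fused 6,8-diene A7. The step is thermal and reagent-free, the whole carbon skeleton is present, and if the ring closure were face-selective this road would be shorter and would need no photochemical equipment. Its weak points are that the closure must create a quaternary centre from a tetrasubstituted ring alkene terminus, which favours the open triene and lets 1,7-hydrogen shifts of the (Z)-triene compete. The face of closure is biased only by the remote C2 silyl ether, so C10 is not secured. The C6=C7 bond of A7 must then be hydrated at C6 with the α-hydroxyl while C8=C9 is spared. The chosen plan sets against this a covalent transfer of the C2 configuration to C10 and C5, and an oxygen that sits on C6 from the key step onward.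

Key step: step 4

Remark: locants follow the labdane-type numbering of the target (C1–C10 decalin, C11–C12 chain, C13–C16 butenolide, C17 hydroxymethyl carbon, C18/C19 gem-dimethyl, C20 angular methyl); β is the face of the C10 methyl group.

Assumption: C9 of 10 and 11 is an epimerisable β-keto-lactone methine drawn as one epimer, and the hydroxyls of the non-isolated borane 19 are drawn free although excess 9-BBN will hold them as borinates until the aqueous base of the coupling.

## Steps

Step 1
Reactants: 1 β-isophorone (3,5,5-trimethylcyclohex-3-en-1-one)
Product: 2 (R)-3,5,5-trimethylcyclohex-3-en-1-ol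
Conditions: (R)-selective NADPH-dependent ketoreductase, NADP+ (cat.), iPrOH, KH2PO4/K2HPO4 buffer pH 7.0, 30 °C
Reagents that add atoms: none
Why: Enzymatic carbonyl reduction with isopropanol as the hydride source; the enzyme has to tell CH2–CMe2 from CH2–C(Me)=, the same kind of discrimination that underlies the enzymatic reduction of 2,2,6-trimethylcyclohexane-1,4-dione at its 4-carbonyl. The neutral buffer should prevent isomerisation to the conjugated α-isomer, and the enzyme sets C2.

Step 2
Reactants: 2 (R)-3,5,5-trimethylcyclohex-3-en-1-ol; 3 2,2,6-trimethyl-4H-1,3-dioxin-4-one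
Product: 5 (R)-3,5,5-trimethylcyclohex-3-en-1-yl 3-oxobutanoate, via acetylketene 4 (not isolated)
Conditions: xylenes, 135 °C, acetone distilled off
Reagents that add atoms: none
Why: Thermal retro-(4+2) fragmentation of the dioxinone releases acetylketene, which the secondary alcohol traps as the acetoacetate under neutral conditions. The carbinol centre is not touched.

Step 3
Reactants: 5 (R)-3,5,5-trimethylcyclohex-3-en-1-yl 3-oxobutanoate; 6 chloroacetyl chloride
Product: 8 (R)-3,5,5-trimethylcyclohex-3-en-1-yl 5-methyl-3-oxo-2,3-dihydrofuran-4-carboxylate, via chloroacetyl tricarbonyl 7 (not isolated)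
Conditions: MgCl2, pyridine, CH2Cl2, 0 °C to rt; then Et3N, rt
Reagents that add atoms: none
Why: C-acylation of the magnesium-chelated β-keto ester enolate, then intramolecular O-alkylation of the acetyl enol by the chloromethyl ketone (5-exo-tet) closes the 3(2H)-furanone. This is the known route from acetoacetates and chloroacetyl chloride to alkyl 5-methyl-3-oxo-2,3-dihydrofuran-4-carboxylates.

Step 4
Reactants: 8 (R)-3,5,5-trimethylcyclohex-3-en-1-yl 5-methyl-3-oxo-2,3-dihydrofuran-4-carboxylate
Product: 10 bridged δ-lactone 1,5-diketone (C2–O–C11 lactone on the α face; acetyl C6–C7 on C5α; hydroxyacetyl C8–C17 on C9; 5β-H; 10β-methyl), via cyclobutane photoadduct 9 (not isolated)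
Conditions: hν (λ ≥ 300 nm, Pyrex), MeCN (0.003 M, degassed), 40 °C, flow; then 1 M HCl, THF–H2O, 0 °C
Reagents that add atoms: water, O
Why: Excitation and intersystem crossing give the triplet furanone, whose C9 adds to C10 of the tethered alkene (6-exo-trig closure of the δ-lactone, the only closure the C9–C11(=O)–O–C2–C1–C10 link allows); the resulting 1,4-biradical (α-oxy radical at C6, secondary radical at C5) recombines to the cyclobutane 9. This is the enone–alkene (2+2) photocycloaddition of 3(2H)-furanones in its ester-tethered intramolecular form, followed by de Mayo retro-aldol opening. The lactone bridge can only span cis positions of ring A, so both new bonds form on the face of the C2 oxygen and the C2 stereocentre fixes C10 (C9 α, methyl β); the necessarily cis-fused cyclobutane puts C6 α on C5, which makes H5 cis to the C10 methyl. In 9 the C6–C9 bond lies between an alkoxy donor and a keto-ester acceptor pair, and acid opens it to the β-keto-lactone enol and an oxocarbenium ion at C6, which water turns into the C6 methyl ketone and the free C17 hydroxyl. The step needs straight regiochemistry and α-face addition, and both are imposed by the short tether, not by the chromophore. Only the minor s-cis ester rotamer can close, so warm, dilute and prolonged irradiation is specified; excited molecules in the other rotamer simply decay. C9 of 10 is epimerisable and its configuration does not matter.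

Step 5
Reactants: 10 bridged δ-lactone 1,5-diketone
Product: 11 C17 tert-butyldiphenylsilyl ether of 10
Conditions: TBDPSCl, imidazole, CH2Cl2, 0 °C
Reagents that add atoms: tert-butyldiphenylsilyl chloride, CC(C)(C)[Si](Cl)(c1ccccc1)c1ccccc1
Why: Selective silylation of the only primary hydroxyl. It is done at once on crude 10, because the free C17 hydroxyl can attack the C11 carbonyl and transfer the lactone to a five-membered tetronic acid.

Step 6
Reactants: 11 C17 tert-butyldiphenylsilyl ether of 10
Product: 13 tricyclic enone (C6 ketone; C7=C8; C17 silyl ether on C8; 9β-H; C2–O–C11 lactone; cis ring fusion), via ketol 12 (not isolated)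
Conditions: TsOH·H2O (cat.), toluene, 80 °C, 4 Å molecular sieves
Reagents that add atoms: none
Why: Acid-catalysed intramolecular aldol condensation (6-enolendo-exo-trig): the methyl ketone enol (C7) attacks the activated C8 ketone and dehydration gives the ketone-conjugated enone, as in the cyclisation of acetoacetate–methyl vinyl ketone adducts to 4-alkoxycarbonyl-3-methylcyclohex-2-enones. C9 equilibrates through its enol to the only epimer that can close ring B, and C5 cannot be lost because the lactone-locked ring A accepts only the cis fusion.

Step 7
Reactants: 13 tricyclic enone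
Product: 14 (6S)-allylic alcohol (6α-OH; C7=C8; 9β-H; lactone and silyl ether unchanged)
Conditions: NaBH4, CeCl3·7H2O, MeOH, −78 to −40 °C
Reagents that add atoms: none
Why: Luche 1,2-reduction of the enone. Hydride should arrive axially on the convex β face, since the α face of C6 is covered by ring A (C4 and its α-methyl) folded under ring B and by the lactone bridge; this gives the 6α-alcohol.

Step 8
Reactants: 14 (6S)-allylic alcohol
Product: 15 α,β-unsaturated δ-lactone (C8=C9 conjugated with C11=O; 6α-OH; C17 silyl ether)
Conditions: DBU (0.5 equiv), toluene, 60 °C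
Reagents that add atoms: none
Why: Base-mediated isomerisation of a β,γ-unsaturated lactone to the conjugated isomer through the dienolate (C9–H removed, C7 protonated). The tetrasubstituted, lactone-conjugated alkene is the thermodynamic position now that C6 is no longer a ketone, and the transient C9 centre disappears as planned.

Step 9
Reactants: 15 α,β-unsaturated δ-lactone
Product: 16 lactol (C11 hemiacetal bridging to O2; mixture at C11; C8=C9; 6α-OH; C17 silyl ether)
Conditions: iBu2AlH (2.2 equiv), CH2Cl2, −78 °C; aq. KNaC4H4O6
Reagents that add atoms: none
Why: Partial reduction of a lactone to the lactol; the aluminium hemiacetal is stable at −78 °C, and one equivalent of hydride is consumed by the C6 hydroxyl.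

Step 10
Reactants: 16 lactol
Product: 17 diene diol (C9 vinyl group C11=C12; C8=C9; 2α-OH; 6α-OH; C17 silyl ether; cis-decalin)
Conditions: Ph3PCH3Br, KOtBu (excess), THF, 0 to 45 °C
Reagents that add atoms: methyltriphenylphosphonium bromide, C[P+](c1ccccc1)(c1ccccc1)c1ccccc1.[Br-]
Why: Wittig methylenation of the lactol through its ring-opened hydroxy-enal form; this releases the C2 hydroxyl. The silyl group on O17 prevents cyclisation onto the aldehyde.

Step 11
Reactants: 17 diene diol; 18 4-bromofuran-2(5H)-one
Product: 20 C17 tert-butyldiphenylsilyl ether of the target, via B-alkyl-9-BBN 19 (not isolated)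
Conditions: 9-BBN (3.5 equiv), THF, 0 °C to rt; then 18, Pd(dppf)Cl2 (10 mol %), AsPh3, K3PO4 (3 M aq.), DMF, rt
Reagents that add atoms: 9-borabicyclo[3.3.1]nonane, B1C2CCCC1CCC2 (its boron unit remains only in 19)
Why: 9-BBN hydroborates the monosubstituted vinyl group at C12 and leaves the tetrasubstituted alkene alone. The B-alkyl Suzuki–Miyaura coupling with the vinylogous acyl bromide then forms C12–C13 and brings in the finished butenolide.

Step 12
Reactants: 20 C17 tert-butyldiphenylsilyl ether of the target
Product: 21 CNP0293367.1, (2S,5R,6S,10S)-configured target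
Conditions: Bu4NF, AcOH, THF, 0 °C to rt
Reagents that add atoms: none
Why: Fluoride cleavage of the primary silyl ether, buffered with acetic acid so that the butenolide is not exposed to basic fluoride.

## Compound list

1 | β-isophorone (3,5,5-trimethylcyclohex-3-en-1-one) | CC1=CC(C)(C)CC(=O)C1 | starting material
2 | (R)-3,5,5-trimethylcyclohex-3-en-1-ol | CC1(C)C[C@H](O)CC(C)=C1 | intermediate
3 | 2,2,6-trimethyl-4H-1,3-dioxin-4-one | CC1=CC(=O)OC(C)(C)O1 | starting material
4 | acetylketene (formed in the flask) | CC(=O)C=C=O | intermediate
5 | (R)-3,5,5-trimethylcyclohex-3-en-1-yl 3-oxobutanoate | CC1(C)C[C@H](OC(=O)CC(C)=O)CC(C)=C1 | intermediate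
6 | chloroacetyl chloride | ClCC(Cl)=O | starting material
7 | (R)-3,5,5-trimethylcyclohex-3-en-1-yl 2-acetyl-4-chloro-3-oxobutanoate (enolised, formed in the flask) | CC1(C)C[C@H](OC(=O)C(C(C)=O)C(=O)CCl)CC(C)=C1 | intermediate
8 | (R)-3,5,5-trimethylcyclohex-3-en-1-yl 5-methyl-3-oxo-2,3-dihydrofuran-4-carboxylate | CC1(C)C[C@H](OC(=O)C2=C(C)OCC2=O)CC(C)=C1 | intermediate
9 | cyclobutane photoadduct: cyclobutane C5–C6–C9–C10 cis-fused to ring A on the α face, δ-lactone C9–C11(=O)–O–C2, furanone ring cis-fused on the side away from ring A (formed in the flask) | CC1(C)C[C@H]2C[C@@]3(C)[C@@H]1[C@]4(C)OCC(=O)[C@]34C(=O)O2 | intermediate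
10 | bridged δ-lactone 1,5-diketone: 5α-acetyl, 9-(hydroxyacetyl), C2–O–C11 lactone on the α face, 5β-H, 10β-methyl (C9 epimerisable, one epimer drawn) | CC1(C)C[C@H](O2)C[C@](C)([C@H](C(=O)CO)C2=O)[C@@H]1C(C)=O | intermediate
11 | C17 tert-butyldiphenylsilyl ether of 10 | CC1(C)C[C@H](O2)C[C@](C)([C@H](C(=O)CO[Si](c3ccccc3)(c3ccccc3)C(C)(C)C)C2=O)[C@@H]1C(C)=O | intermediate
12 | ketol: ring B closed, C6 ketone, C8 tertiary hydroxyl (C8 configuration not defined), 9β-H (formed in the flask) | CC1(C)C[C@H]2C[C@@]3(C)[C@@H]1C(=O)CC(O)(CO[Si](c4ccccc4)(c4ccccc4)C(C)(C)C)[C@H]3C(=O)O2 | intermediate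
13 | tricyclic enone: C6 ketone, C7=C8, C17 silyl ether, 9β-H, C2–O–C11 lactone, cis ring fusion | CC1(C)C[C@H]2C[C@@]3(C)[C@@H]1C(=O)C=C(CO[Si](c4ccccc4)(c4ccccc4)C(C)(C)C)[C@H]3C(=O)O2 | intermediate
14 | (6S)-allylic alcohol: 6α-OH, C7=C8, 9β-H, lactone and silyl ether as in 13 | CC1(C)C[C@H]2C[C@@]3(C)[C@@H]1[C@@H](O)C=C(CO[Si](c4ccccc4)(c4ccccc4)C(C)(C)C)[C@H]3C(=O)O2 | intermediate
15 | α,β-unsaturated δ-lactone: C8=C9 conjugated with C11=O, 6α-OH, C17 silyl ether | CC1(C)C[C@H]2C[C@@]3(C)[C@@H]1[C@@H](O)CC(CO[Si](c4ccccc4)(c4ccccc4)C(C)(C)C)=C3C(=O)O2 | intermediate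
16 | lactol of 15 (C11 hemiacetal, mixture at C11) | CC1(C)C[C@H]2C[C@@]3(C)[C@@H]1[C@@H](O)CC(CO[Si](c4ccccc4)(c4ccccc4)C(C)(C)C)=C3C(O)O2 | intermediate
17 | diene diol: 9-vinyl, C8=C9, 2α-OH, 6α-OH, C17 silyl ether, cis-decalin | CC1(C)C[C@H](O)C[C@]2(C)C(C=C)=C(CO[Si](c3ccccc3)(c3ccccc3)C(C)(C)C)C[C@H](O)[C@H]12 | intermediate
18 | 4-bromofuran-2(5H)-one | BrC1=CC(=O)OC1 | starting material
19 | B-alkyl-9-BBN: boron on C12 (hydroxyls drawn free, formed in the flask) | CC1(C)C[C@H](O)C[C@]2(C)C(CCB3C4CCCC3CCC4)=C(CO[Si](c3ccccc3)(c3ccccc3)C(C)(C)C)C[C@H](O)[C@H]12 | intermediate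
20 | C17 tert-butyldiphenylsilyl ether of the target | CC1(C)C[C@H](O)C[C@]2(C)C(CCC3=CC(=O)OC3)=C(CO[Si](c3ccccc3)(c3ccccc3)C(C)(C)C)C[C@H](O)[C@H]12 | intermediate
21 | CNP0293367.1: 4-{2-[(2S,5R,6S,10S)-2,6-dihydroxy-8-(hydroxymethyl)-4,4,10-trimethyl-cis-decal-8-en-9-yl]ethyl}furan-2(5H)-one (labdane-type locants) | CC1(C)C[C@H](O)C[C@]2(C)C(CCC3=CC(=O)OC3)=C(CO)C[C@H](O)[C@H]12 | target

## Step count and risk

Total step count: 12. Longest linear sequence: 12 steps (1 to 21); compounds 3, 6 and 18 are bought.

**Step 4 (key step).** The most likely failure is slow cycloaddition. Only the sparsely populated s-cis ester rotamer can close, and rotamer exchange is slower than triplet decay, so long irradiation may let photodegradation or disproportionation of the biradical beside the quaternary C4 take over. After the opening, migration of the lactone acyl group to the freed C17 hydroxyl is a second hazard. The fallback makes the same two bonds thermally with a ketene, where the ester can rotate during the lifetime of the reactive species and the ketene polarity (carbonyl carbon to C5, terminus to C10) agrees with the tether. It sets out from 2: opening of 2,2-dimethyl-1,3-dioxane-4,6-dione in toluene at 100 °C gives the malonic half-ester F1, and oxalyl chloride gives the acid chloride F2. Slow addition of F2 to Et3N in toluene at reflux generates the (alkoxycarbonyl)ketene F3, which should add across C5=C10 to the cis-fused cyclobutanone β-keto-lactone F4. C-acylation of F4 at C9 with (tert-butyldiphenylsilyloxy)acetyl chloride (MgCl2, Et3N) gives the 2-acylcyclobutanone F5. Addition of MeMgBr/CeCl3 to the strained C6 ketone at −78 °C is followed by retro-aldol opening of C6–C9, and the route is rejoined at 11 with O17 already silylated.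

**Step 6.** Hot acid may open the strained β-keto-lactone hydrolytically (then decarboxylation), the C17 enol may attack C6 in a competing aldol mode, or the silyl ether may be lost. The fallback closes ring B by addition–elimination instead of aldol dehydration and sets out from 11. NaH and PhNTf2 give the enol triflate F6 of the β-keto-lactone; LiN(SiMe3)2 at −78 °C forms the methyl ketone enolate, which adds to C8 and expels triflate to give the β,γ-unsaturated ketone F7 with C8=C9 already in place. NaBH4/CeCl3 reduction of F7 rejoins the route at 15.

**Step 7.** Face selection at C6 may be poor or reversed, because the β face carries the 1,3-related angular methyl group. The fallback corrects the centre by inversion and sets out from 13. The 6β-alcohol F8 is isomerised with DBU to the conjugated lactone F9; Mitsunobu reaction of F9 with chloroacetic acid (PPh3, diisopropyl azodicarboxylate) gives the inverted chloroacetate F10, and thiourea/NaHCO3 removes the chloroacetyl group, rejoining the route at 15.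

**Step 11.** Transmetallation of the hindered alkylborane may be slow, so that protodeboronation and base-induced decomposition of the bromobutenolide compete. The fallback separates hydroboration from coupling and uses a reductive cross-electrophile coupling; it sets out from 17. Hydroboration with 9-BBN and oxidation with NaBO3 give the primary alcohol F11; I2, PPh3 and imidazole convert the primary hydroxyl selectively into the iodide F12. Nickel-catalysed reductive coupling of F12 with 18 (NiBr2(dme), 4,4′-di-tert-butyl-2,2′-bipyridine, Zn, dimethylacetamide) rejoins the route at 20.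

**Step 1.** Enantiodiscrimination may be low because the two flanks of the ketone differ only at the β-carbons, and the substrate may isomerise to the conjugated ketone. The fallback is a classical resolution and sets out from 1. NaBH4/CeCl3 gives the racemic alcohol F13; esterification with (S)-O-acetylmandelic acid (dicyclohexylcarbodiimide, 4-dimethylaminopyridine) and separation of the diastereomers gives the (R)-alcohol mandelate F14, and LiOH hydrolysis rejoins the route at 2.

## Further compounds

F1 | step 4 | (R)-3,5,5-trimethylcyclohex-3-en-1-yl hydrogen malonate | CC1(C)C[C@H](OC(=O)CC(O)=O)CC(C)=C1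
F2 | step 4 | (R)-3,5,5-trimethylcyclohex-3-en-1-yl 3-chloro-3-oxopropanoate | CC1(C)C[C@H](OC(=O)CC(Cl)=O)CC(C)=C1
F3 | step 4 | (R)-3,5,5-trimethylcyclohex-3-en-1-yl 3-oxoprop-2-enoate (alkoxycarbonylketene) | CC1(C)C[C@H](OC(=O)C=C=O)CC(C)=C1
F4 | step 4 | cis-fused cyclobutanone β-keto-lactone (C6 ring ketone bonded to C5 and C9; C9–C10 bond; C2–O–C11 lactone) | CC1(C)C[C@H]2C[C@@]3(C)[C@@H]1C(=O)[C@H]3C(=O)O2
F5 | step 4 | 9-[(tert-butyldiphenylsilyloxy)acetyl] derivative of F4 | CC1(C)C[C@H]2C[C@@]3(C)[C@@H]1C(=O)[C@@]3(C(=O)CO[Si](c4ccccc4)(c4ccccc4)C(C)(C)C)C(=O)O2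
F6 | step 6 | C8 enol triflate of 11 (alkene geometry not defined) | CC1(C)C[C@H]2C[C@@](C)([C@@H]1C(C)=O)C(C(=O)O2)=C(CO[Si](c3ccccc3)(c3ccccc3)C(C)(C)C)OS(=O)(=O)C(F)(F)F
F7 | step 6 | β,γ-unsaturated ketone (C6 ketone, C8=C9 conjugated with the lactone) | CC1(C)C[C@H]2C[C@@]3(C)[C@@H]1C(=O)CC(CO[Si](c4ccccc4)(c4ccccc4)C(C)(C)C)=C3C(=O)O2
F8 | step 7 | 6-epimer of 14 (6β-OH) | CC1(C)C[C@H]2C[C@@]3(C)[C@@H]1[C@H](O)C=C(CO[Si](c4ccccc4)(c4ccccc4)C(C)(C)C)[C@H]3C(=O)O2
F9 | step 7 | 6-epimer of 15 (6β-OH) | CC1(C)C[C@H]2C[C@@]3(C)[C@@H]1[C@H](O)CC(CO[Si](c4ccccc4)(c4ccccc4)C(C)(C)C)=C3C(=O)O2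
F10 | step 7 | 6α-chloroacetate of 15 | CC1(C)C[C@H]2C[C@@]3(C)[C@@H]1[C@@H](OC(=O)CCl)CC(CO[Si](c4ccccc4)(c4ccccc4)C(C)(C)C)=C3C(=O)O2
F11 | step 11 | C12 primary alcohol from 17 | CC1(C)C[C@H](O)C[C@]2(C)C(CCO)=C(CO[Si](c3ccccc3)(c3ccccc3)C(C)(C)C)C[C@H](O)[C@H]12
F12 | step 11 | C12 iodide from F11 | CC1(C)C[C@H](O)C[C@]2(C)C(CCI)=C(CO[Si](c3ccccc3)(c3ccccc3)C(C)(C)C)C[C@H](O)[C@H]12
F13 | step 1 | racemic 3,5,5-trimethylcyclohex-3-en-1-ol | CC1(C)CC(O)CC(C)=C1
F14 | step 1 | (R)-3,5,5-trimethylcyclohex-3-en-1-yl (S)-2-acetoxy-2-phenylacetate | CC(=O)O[C@H](C(=O)O[C@@H]1CC(C)=CC(C)(C)C1)c1ccccc1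
A1 | alternative 1 | ten-membered dienedione: (Z)-enone C2(=O)–C1=C10, C6 ketone, C8=C9 with both silyloxy side arms | C/C1=C/C(=O)CC(C)(C)CC(=O)C/C(CO[Si](C)(C)C(C)(C)C)=C1/CCO[Si](C)(C)C(C)(C)C
A2 | alternative 1 | cis-decalin-2,6-dione with the C8=C9 alkene | CC1(C)CC(=O)C[C@]2(C)C(CCO[Si](C)(C)C(C)(C)C)=C(CO[Si](C)(C)C(C)(C)C)CC(=O)[C@H]12
A3 | alternative 2 | 2-methoxy-6-methyl-1,4-benzoquinone | COC1=CC(=O)C=C(C)C1=O
A4 | alternative 2 | 4-methyl-2-(triisopropylsilyloxy)penta-1,3-diene | CC(C)=CC(=C)O[Si](C(C)C)(C(C)C)C(C)C
A5 | alternative 2 | cis-fused quinone Diels–Alder adduct (C2 silyl enol ether, C6 and C9 ketones, C8 methyl enol ether) | CC1(C)C=C(O[Si](C(C)C)(C(C)C)C(C)C)C[C@]2(C)C(=O)C(OC)=CC(=O)[C@H]12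
A6 | alternative 3 | (6Z)-triene on ring A (C10=C5, C6=C7, C8=C9; three silyl ethers) | CC1=C(\C=C/C(CO[Si](C)(C)C(C)(C)C)=C/CCO[Si](C)(C)C(C)(C)C)C(C)(C)C[C@H](O[Si](C)(C)C(C)(C)C)C1
A7 | alternative 3 | cis-fused 6,8-diene with quaternary C10 | CC1(C)C[C@H](O[Si](C)(C)C(C)(C)C)C[C@]2(C)C(CCO[Si](C)(C)C(C)(C)C)=C(CO[Si](C)(C)C(C)(C)C)C=C[C@H]12
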